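**Plan**
1. Retrosynthesis: cut the C3–O ester bond (side-chain acid 28), then the C6–C7 bond of ring B (decarboxylative radical cyclisation; C8=O and C9–OH are unmasked after it), then C8–C9 (alkoxyallylboration of a C9 aldehyde) and C7=C11 (cross metathesis), which leaves a ring A lactone aldehyde.
2. Forward: ring A is built first from 1,4-dioxaspiro[4.5]decan-7-one; the chain C9–C8–C7(=C11) is grown on C10; ring B is closed last by joining C6 to C7; the C3 ester is attached afterwards.
3. Feature that makes the ring closure possible: C5 of ring A is quaternary, so the C6 radical released from the C5–CH2–CO2– arm has no β-hydrogen and must add (6-exo) to C7; loss of a methyl hydrogen from the C11 radical then writes the isopropenyl group on C7 of ring B.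
4. Stereochemistry: C10 from D-proline hydroxymethylation; C5 by cuprate addition anti to the C10 arm; C3 by hydride attack anti to the axial C5 arm; C4 by OH-directed hydrogenation; C9 and C8 by (Z)-γ-alkoxyallylboration; C7 by the chair transition state of the cyclisation; C4' from (R)-pent-1-en-3-ol.
5. Protecting groups: the C3 hydroxyl and the carboxyl of the C5 arm protect each other as a bridged lactone; C8-OPMB and C9-OTBS are removed in that order at the end.

Key step: step 15

Remark: eremophilane numbering of the target is used for the ring carbons of all intermediates (C1–C10 ring carbons, C11–C13 isopropenyl, C14 methyl on C5, C15 methyl on C4); β is the face of the C5 methyl, α the opposite face. Allyl 4-methoxybenzyl ether and (R)-pent-1-en-3-ol are taken as commercial.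

**Step 1**
Reactants: 1 1,4-dioxaspiro[4.5]decan-7-one
Product: 2 (8R)-8-(hydroxymethyl)-1,4-dioxaspiro[4.5]decan-7-one
Conditions: aq. HCHO, D-proline (30 mol%), DMSO, rt
Reagents that add atoms: formaldehyde, C=O
Why: Proline-catalysed α-hydroxymethylation (enamine aldol with formaldehyde): the enamine should form on the C8 side away from the ketal, and the carboxylic acid of D-proline delivers formaldehyde to one enamine face, which sets the future C10 as (R).

**Step 2**
Reactants: 2 (8R)-8-(hydroxymethyl)-1,4-dioxaspiro[4.5]decan-7-one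
Product: 3 (8R)-8-(TBDPS-oxymethyl)-1,4-dioxaspiro[4.5]decan-7-one
Conditions: tBuPh2SiCl, imidazole, CH2Cl2, 0 °C to rt
Reagents that add atoms: tert-butyl(chloro)diphenylsilane, CC(C)(C)[Si](Cl)(c1ccccc1)c1ccccc1
Why: Imidazole-mediated silylation of the primary alcohol blocks retro-aldol and dehydration of the β-hydroxy ketone; the stereocentre is not touched.

**Step 3**
Reactants: 3 (8R)-8-(TBDPS-oxymethyl)-1,4-dioxaspiro[4.5]decan-7-one
Product: 5 C6-methyl ketone (both C6 epimers), via lithium enolate 4 (not isolated)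
Conditions: LiN(iPr)2, THF, −78 °C; MeI, −78 to −40 °C
Reagents that add atoms: iodomethane, CI
Why: Kinetic enolate alkylation: the amide base should remove a proton from the C6 methylene and not the tertiary C8–H, and methylation installs the future C15; this carbon becomes sp2 in step 4, so its configuration does not matter.

**Step 4**
Reactants: 5 C6-methyl ketone
Product: 7 enone (4S)-4-(TBDPS-oxymethyl)-3-(1,3-dioxolan-2-ylmethyl)-2-methylcyclohex-2-en-1-one, via tertiary carbinol 6 (not isolated)
Conditions: (1,3-dioxolan-2-ylmethyl)MgBr, CeCl3, THF, −78 to 0 °C; then 1 M HCl, THF, 0 °C to rt (brief)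
Reagents that add atoms: (1,3-dioxolan-2-ylmethyl)magnesium bromide, Br[Mg]CC1OCCO1
Why: Organocerium 1,2-addition to the hindered ketone, then acid hydrolysis of the ring ketal and β-elimination of water (the ketal counterpart of a Stork–Danheiser transposition) gives the enone with the C5 arm in place; the aldehyde acetal hydrolyses more slowly than the ketone ketal, and C10 is not touched.

**Step 5**
Reactants: 7 enone
Product: 9 α-phenylselanyl ketone (C5 quaternary; C14 trans to the C10 arm), via trimethylsilyl enol ether 8 (not isolated)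
Conditions: Me2CuLi, Me3SiCl, THF, −78 to −20 °C; then PhSeCl, −78 °C
Reagents that add atoms: lithium dimethylcuprate, [Li+].C[Cu-]C; benzeneselenenyl chloride, Cl[Se]c1ccccc1
Why: Me3SiCl-accelerated cuprate conjugate addition should deliver the methyl to C5 anti to the C10 CH2OTBDPS group, which sets the quaternary centre; the regiodefined enol silane is then selenenylated at C4.

**Step 6**
Reactants: 9 α-phenylselanyl ketone
Product: 11 exocyclic enone (C3 ketone; C4 methylidene), via selenoxide 10 (not isolated)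
Conditions: H2O2 (30%), pyridine, CH2Cl2, 0 °C to rt
Reagents that add atoms: none
Why: Selenoxide syn-elimination: the only β-hydrogens are those of the methyl group because C5 is quaternary, so only the exocyclic methylene ketone can form.

**Step 7**
Reactants: 11 exocyclic enone
Product: 12 allylic alcohol (3α-OH)
Conditions: iBu2AlH, CH2Cl2, −78 °C
Reagents that add atoms: none
Why: 1,2-reduction: with the C10 arm equatorial the C5 CH2-dioxolanyl arm is axial on the α face, so the bulky aluminium hydride should attack C3 from the β face and give the axial 3α-OH cis to that arm (C3 R).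

**Step 8**
Reactants: 12 allylic alcohol
Product: 13 ring A alcohol (3α-OH; 4β-methyl)
Conditions: H2 (1 atm), [Ir(cod)(PCy3)(py)]PF6 (cat.), CH2Cl2, rt
Reagents that add atoms: none
Why: Hydroxyl-directed hydrogenation: iridium bound to the C3–OH delivers hydrogen to the α face of the methylidene group, which sets C4 with the methyl trans to the OH and cis to C14.

**Step 9**
Reactants: 13 ring A alcohol
Product: 15 bridged lactone (O–C3 to C5–CH2–CO), via bridged lactol 14 (not isolated)
Conditions: 1 M HCl, THF/H2O, rt; then NaHCO3, TEMPO (cat.), PhI(OAc)2, CH2Cl2/H2O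
Reagents that add atoms: water, O
Why: Acetal hydrolysis frees the aldehyde, which the 1,3-diaxial C3–OH traps as a lactol; oxoammonium (TEMPO) oxidation gives the δ-lactone, which protects the C3 hydroxyl and the future carboxylic acid at once.

**Step 10**
Reactants: 15 bridged lactone
Product: 16 lactone alcohol (C9 OH)
Conditions: Bu4NF, AcOH, THF, 0 °C to rt
Reagents that add atoms: none
Why: Fluoride cleavage of the silyl ether; acetic acid buffering keeps the lactone closed.

**Step 11**
Reactants: 16 lactone alcohol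
Product: 17 lactone aldehyde (C9 CHO)
Conditions: Dess–Martin periodinane, NaHCO3, CH2Cl2, 0 °C
Reagents that add atoms: none
Why: Dess–Martin oxidation of the primary alcohol under buffered conditions; the α-centre C10 next to the quaternary C5 should not epimerise.

**Step 12**
Reactants: 17 lactone aldehyde
Product: 19 homoallylic alcohol (9R-OH; 8R-OPMB; vinyl), via borinate ester 18 (not isolated)
Conditions: allyl PMB ether, s-BuLi, THF, −78 °C; (−)-Ipc2BOMe; BF3·OEt2; then 17, −78 °C; work-up HOCH2CH2NH2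
Reagents that add atoms: allyl 4-methoxybenzyl ether (as its (Z)-γ-alkoxyallyl-B(Ipc)2 derivative), C=CCOCc1ccc(OC)cc1
Why: Brown (Z)-γ-alkoxyallylboration through a chair transition state gives the syn 8,9-diol monoether; the Ipc groups derived from (+)-α-pinene direct attack to the Si face of the aldehyde (C9 R, C8 R), matched with Felkin–Anh control by C10.

**Step 13**
Reactants: 19 homoallylic alcohol
Product: 20 C9 TBS ether
Conditions: tBuMe2SiOTf, 2,6-lutidine, CH2Cl2, −78 to 0 °C
Reagents that add atoms: tert-butyldimethylsilyl trifluoromethanesulfonate, CC(C)(C)[Si](C)(C)OS(=O)(=O)C(F)(F)F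
Why: Silyl triflate silylation of the hindered secondary alcohol; no stereocentre is touched.

**Step 14**
Reactants: 20 C9 TBS ether
Product: 21 prenyl-type alkene (C7=C11Me2)
Conditions: second-generation Grubbs catalyst RuCl2(=CHPh)(H2IMes)(PCy3) (cat.), 2-methylbut-2-ene (solvent), 40 °C
Reagents that add atoms: 2-methylbut-2-ene, CC=C(C)C
Why: Olefin cross metathesis with 2-methylbut-2-ene turns the vinyl group into the trisubstituted alkene that carries C11–C13; no stereocentre is touched.

**Step 15**
Reactants: 21 prenyl-type alkene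
Product: 23 cis-decalin (ring B closed; 7β-isopropenyl; 3-OH free), via lithium carboxylate 22 (not isolated)
Conditions: LiOH, THF/H2O, rt; then Ir[dF(CF3)ppy]2(dtbbpy)PF6 (cat.), Co(dmgH)2(py)Cl (cat.), MeCN/H2O, blue LED (450 nm), rt
Reagents that add atoms: none
Why: Proposed new method: the excited iridium photocatalyst oxidises the carboxylate of 22, loss of CO2 gives the neopentyl-type C6 radical, this adds to C7 of the C7=C11 alkene, and the tertiary C11 radical is taken up by the divalent cobalt of the cobaloxime, which removes a methyl hydrogen (released as H2) and leaves the isopropenyl group; the closest known reaction types are the photoredox/cobaloxime decarboxylative Heck-type olefination of aliphatic acids and the cobaloxime-catalysed alkyl-Heck cyclisation of alkyl iodides. Ring B closes in the 6-exo-trig mode through a chair transition state of the cis-fused decalin in which C8-OPMB, C9-OTBS and the CMe2 terminus are equatorial, so C7 is set with the isopropenyl group cis to C14 (control by C5, C8, C9 and C10). The quaternary C5 makes the event possible: the C6 radical has no β-hydrogen, so cobalt cannot desaturate it before it cyclises, and the gem-dialkyl effect speeds the closure. Attack at the CH end (C7) and not at the disubstituted C11 follows from sterics and ring size, and abstraction of a methyl C–H and not the hindered axial C7–H is the usual Hofmann sense of cobaloxime hydrogen abstraction. The step also needs oxidation of the carboxylate in the presence of the PMB ether, which the moderate excited-state potential of the iridium catalyst should secure.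

**Step 16**
Reactants: 24 (R)-pent-1-en-3-ol; 25 angelic acid
Product: 27 (R)-pent-1-en-3-yl angelate, via mixed anhydride 26 (not isolated)
Conditions: 2,4,6-Cl3C6H2COCl, Et3N, toluene, rt; then 24, 80 °C
Reagents that add atoms: none
Why: Yamaguchi-type mixed-anhydride acylation without a nucleophilic catalyst should keep the (Z)-geometry of the angelate; the (R) carbinol centre is acylated with retention.

**Step 17**
Reactants: 27 (R)-pent-1-en-3-yl angelate
Product: 28 (2E,4R)-4-(angeloyloxy)hex-2-enoic acid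
Conditions: acrylic acid, second-generation Hoveyda–Grubbs catalyst RuCl2(=CH-C6H4-2-OiPr)(H2IMes) (cat.), CH2Cl2, 40 °C
Reagents that add atoms: acrylic acid, C=CC(=O)O
Why: Olefin cross metathesis of the terminal alkene with acrylic acid should give the (E)-enoic acid; the trisubstituted, electron-poor angelate alkene is inert to the catalyst.

**Step 18**
Reactants: 23 cis-decalin; 28 (2E,4R)-4-(angeloyloxy)hex-2-enoic acid
Product: 30 C3 ester of 23, via mixed anhydride 29 (not isolated)
Conditions: 2,4,6-Cl3C6H2COCl, Et3N, THF, rt; then 23, DMAP, toluene, rt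
Reagents that add atoms: none
Why: Yamaguchi esterification of the only free hydroxyl (equatorial C3–OH); C8 and C9 stay protected and no stereocentre is touched.

**Step 19**
Reactants: 30 C3 ester
Product: 31 C8 alcohol
Conditions: DDQ, CH2Cl2/pH 7 buffer, 0 °C
Reagents that add atoms: none
Why: Oxidative cleavage of the PMB ether by DDQ (benzylic hydride abstraction, then hydrolysis); the esters, alkenes and silyl ether are inert.

**Step 20**
Reactants: 31 C8 alcohol
Product: 32 C8 ketone (9-OTBS)
Conditions: Dess–Martin periodinane, NaHCO3, CH2Cl2, 0 °C to rt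
Reagents that add atoms: none
Why: Dess–Martin oxidation under buffered, non-enolising conditions gives the β,γ-unsaturated ketone, so C7 and C9 should keep their configuration and the alkene should stay out of conjugation.

**Step 21**
Reactants: 32 C8 ketone
Product: 33 target (CNP0190706.1)
Conditions: HF·pyridine, pyridine, THF, 0 °C to rt
Reagents that add atoms: none
Why: Buffered fluoride desilylation frees the C9 hydroxyl of the α-silyloxy ketone without enolisation and without touching the esters.

**Compound list**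
1 | 1,4-dioxaspiro[4.5]decan-7-one | O=C1CCCC2(C1)OCCO2 | starting material
2 | (8R)-8-(hydroxymethyl)-1,4-dioxaspiro[4.5]decan-7-one | OC[C@H]1CCC2(CC1=O)OCCO2 | intermediate
3 | (8R)-8-{[tert-butyl(diphenyl)silyl]oxymethyl}-1,4-dioxaspiro[4.5]decan-7-one | CC(C)(C)[Si](OC[C@H]1CCC2(CC1=O)OCCO2)(c1ccccc1)c1ccccc1 | intermediate
4 | lithium C6=C7 enolate of 3 (8R) | [Li+].[O-]C1=CC2(CC[C@@H]1CO[Si](c1ccccc1)(c1ccccc1)C(C)(C)C)OCCO2 | intermediate
5 | (8R)-8-{[tert-butyl(diphenyl)silyl]oxymethyl}-6-methyl-1,4-dioxaspiro[4.5]decan-7-one (both C6 epimers) | CC(C)(C)[Si](OC[C@H]1CCC2(C(C)C1=O)OCCO2)(c1ccccc1)c1ccccc1 | intermediate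
6 | (8R)-8-{[tert-butyl(diphenyl)silyl]oxymethyl}-7-(1,3-dioxolan-2-ylmethyl)-6-methyl-1,4-dioxaspiro[4.5]decan-7-ol (epimers at C6 and C7) | CC(C)(C)[Si](OC[C@H]1CCC2(C(C)C1(O)CC1OCCO1)OCCO2)(c1ccccc1)c1ccccc1 | intermediate
7 | (4S)-4-{[tert-butyl(diphenyl)silyl]oxymethyl}-3-(1,3-dioxolan-2-ylmethyl)-2-methylcyclohex-2-en-1-one | CC(C)(C)[Si](OC[C@H]1CCC(=O)C(C)=C1CC1OCCO1)(c1ccccc1)c1ccccc1 | intermediate
8 | ring A trimethylsilyl enol ether: C3 OSiMe3, C3=C4, C4 methyl, C5 β-methyl and α-CH2-(1,3-dioxolan-2-yl), C10 α-CH2OTBDPS | [C@H]1(CO[Si](c2ccccc2)(c2ccccc2)C(C)(C)C)CCC(O[Si](C)(C)C)=C(C)[C@@]1(C)CC1OCCO1 | intermediate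
9 | ring A ketone with C4 methyl and C4 phenylselanyl (C4 configuration open), C5 β-methyl and α-CH2-(1,3-dioxolan-2-yl), C10 α-CH2OTBDPS | [C@H]1(CO[Si](c2ccccc2)(c2ccccc2)C(C)(C)C)CCC(=O)C(C)([Se]c2ccccc2)[C@@]1(C)CC1OCCO1 | intermediate
10 | selenoxide of 9 | [C@H]1(CO[Si](c2ccccc2)(c2ccccc2)C(C)(C)C)CCC(=O)C(C)([Se](=O)c2ccccc2)[C@@]1(C)CC1OCCO1 | intermediate
11 | ring A C3 ketone with C4 methylidene, C5 β-methyl and α-CH2-(1,3-dioxolan-2-yl), C10 α-CH2OTBDPS | [C@H]1(CO[Si](c2ccccc2)(c2ccccc2)C(C)(C)C)CCC(=O)C(=C)[C@@]1(C)CC1OCCO1 | intermediate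
12 | allylic alcohol: as 11 with 3α-OH (3R) | [C@H]1(CO[Si](c2ccccc2)(c2ccccc2)C(C)(C)C)CC[C@@H](O)C(=C)[C@@]1(C)CC1OCCO1 | intermediate
13 | (1R,2R,3S,4S)-4-{[tert-butyl(diphenyl)silyl]oxymethyl}-3-(1,3-dioxolan-2-ylmethyl)-2,3-dimethylcyclohexan-1-ol (3α-OH, 4β-methyl, 5β-methyl, 10β-H) | [C@H]1(CO[Si](c2ccccc2)(c2ccccc2)C(C)(C)C)CC[C@@H](O)[C@H](C)[C@@]1(C)CC1OCCO1 | intermediate
14 | bridged lactol (2-oxabicyclo[3.3.1]nonan-3-ol core, O on C3, C5–CH2–CH(OH)); other centres as in 13; anomers | [C@H]1(CO[Si](c3ccccc3)(c3ccccc3)C(C)(C)C)CC[C@@H](O2)[C@H](C)[C@@]1(C)CC2O | intermediate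
15 | bridged δ-lactone (2-oxabicyclo[3.3.1]nonan-3-one core) between the C3 oxygen and the C5 CH2CO arm; 4β-methyl, 5β-methyl, C10 α-CH2OTBDPS | [C@H]1(CO[Si](c3ccccc3)(c3ccccc3)C(C)(C)C)CC[C@@H](O2)[C@H](C)[C@@]1(C)CC2=O | intermediate
16 | lactone 15 with free C9 hydroxymethyl | [C@H]1(CO)CC[C@@H](O2)[C@H](C)[C@@]1(C)CC2=O | intermediate
17 | lactone aldehyde (C10 α-CHO) | [C@H]1(C=O)CC[C@@H](O2)[C@H](C)[C@@]1(C)CC2=O | intermediate
18 | diisopinocampheylborinate ester of 19 (B on the C9 oxygen) | [C@H]1([C@@H](OB([C@@H]3C[C@@H]4C[C@@H](C4(C)C)[C@H]3C)[C@@H]3C[C@@H]4C[C@@H](C4(C)C)[C@H]3C)[C@H](OCc3ccc(OC)cc3)C=C)CC[C@@H](O2)[C@H](C)[C@@]1(C)CC2=O | intermediate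
19 | lactone with C10 side chain (9R)-CH(OH)–(8R)-CH(OPMB)–CH=CH2 (syn) | [C@H]1([C@@H](O)[C@H](OCc3ccc(OC)cc3)C=C)CC[C@@H](O2)[C@H](C)[C@@]1(C)CC2=O | intermediate
20 | C9 tert-butyldimethylsilyl ether of 19 | [C@H]1([C@@H](O[Si](C)(C)C(C)(C)C)[C@H](OCc3ccc(OC)cc3)C=C)CC[C@@H](O2)[C@H](C)[C@@]1(C)CC2=O | intermediate
21 | lactone with C10 side chain (9R)-CH(OTBS)–(8R)-CH(OPMB)–CH=C(CH3)2 | [C@H]1([C@@H](O[Si](C)(C)C(C)(C)C)[C@H](OCc3ccc(OC)cc3)C=C(C)C)CC[C@@H](O2)[C@H](C)[C@@]1(C)CC2=O | intermediate
22 | lithium carboxylate from lactone opening of 21 (3α-OH free, C5–CH2–CO2Li) | [C@H]1([C@@H](O[Si](C)(C)C(C)(C)C)[C@H](OCc3ccc(OC)cc3)C=C(C)C)CC[C@@H](O)[C@H](C)[C@@]1(C)CC(=O)[O-].[Li+] | intermediate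
23 | (3R,4R,5R,7R,8R,9R,10S)-9-(tert-butyldimethylsilyloxy)-8-(4-methoxybenzyloxy)eremophil-11-en-3-ol (cis-decalin; 3α-OH, 7β-isopropenyl, 8α-OPMB, 9β-OTBS, 10β-H) | C=C(C)[C@H]1C[C@@]2(C)[C@H](CC[C@@H](O)[C@@H]2C)[C@@H](O[Si](C)(C)C(C)(C)C)[C@@H]1OCc1ccc(OC)cc1 | intermediate
24 | (3R)-pent-1-en-3-ol | CC[C@@H](O)C=C | starting material
25 | angelic acid, (2Z)-2-methylbut-2-enoic acid | C/C=C(/C)C(=O)O | starting material
26 | (2Z)-2-methylbut-2-enoic 2,4,6-trichlorobenzoic anhydride | C/C=C(/C)C(=O)OC(=O)c1c(Cl)cc(Cl)cc1Cl | intermediate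
27 | (3R)-pent-1-en-3-yl (2Z)-2-methylbut-2-enoate | C/C=C(/C)C(=O)O[C@H](CC)C=C | intermediate
28 | (2E,4R)-4-{[(2Z)-2-methylbut-2-enoyl]oxy}hex-2-enoic acid | C/C=C(/C)C(=O)O[C@H](CC)/C=C/C(=O)O | intermediate
29 | mixed anhydride of 28 with 2,4,6-trichlorobenzoic acid | C/C=C(/C)C(=O)O[C@H](CC)/C=C/C(=O)OC(=O)c1c(Cl)cc(Cl)cc1Cl | intermediate
30 | C3 ester of 23 with acid 28 (8α-OPMB, 9β-OTBS) | C=C(C)[C@H]1C[C@@]2(C)[C@H](CC[C@@H](OC(=O)/C=C/[C@@H](CC)OC(=O)/C(C)=C\C)[C@@H]2C)[C@@H](O[Si](C)(C)C(C)(C)C)[C@@H]1OCc1ccc(OC)cc1 | intermediate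
31 | 8α-alcohol from 30 (9β-OTBS) | C=C(C)[C@H]1C[C@@]2(C)[C@H](CC[C@@H](OC(=O)/C=C/[C@@H](CC)OC(=O)/C(C)=C\C)[C@@H]2C)[C@@H](O[Si](C)(C)C(C)(C)C)[C@@H]1O | intermediate
32 | 8-ketone, 9β-OTBS ether of the target | C=C(C)[C@H]1C[C@@]2(C)[C@H](CC[C@@H](OC(=O)/C=C/[C@@H](CC)OC(=O)/C(C)=C\C)[C@@H]2C)[C@@H](O[Si](C)(C)C(C)(C)C)C1=O | intermediate
33 | (3R,4R,5R,7R,9R,10S)-9-hydroxy-8-oxoeremophil-11-en-3-yl (2E,4R)-4-{[(2Z)-2-methylbut-2-enoyl]oxy}hex-2-enoate | C=C(C)[C@H]1C[C@@]2(C)[C@H](CC[C@@H](OC(=O)/C=C/[C@@H](CC)OC(=O)/C(C)=C\C)[C@@H]2C)[C@@H](O)C1=O | target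

Total step count: 21. Longest linear sequence: 19 (steps 1–15 and 18–21).

**Three steps most likely to fail**

1. Step 15 (Proposed new method). What may go wrong: hydrogen transfer from C8–H to the C6 radical before ring closure; hydrogen-atom capture by the C11 radical instead of cobalt-mediated hydrogen loss; hydrogen abstraction at C7–H in place of a methyl hydrogen; slow oxidation of the primary carboxylate. Fallback by radical addition–fragmentation, which needs no hydrogen abstraction: starting from 20, cross metathesis with 2-methylallyl phenyl sulfone (second-generation Hoveyda–Grubbs catalyst) should give the allyl sulfone F1 (E/Z mixture, both usable). LiOH opens its lactone to the lithium carboxylate F2. Irradiation with Ir[dF(CF3)ppy]2(dtbbpy)PF6 alone (blue LED, MeCN/H2O) generates the C6 radical, which adds 6-exo to C7; the β-phenylsulfonyl radical is expelled and reduced to sulfinate. This is the intramolecular form of the known photoredox decarboxylative allylation with allyl sulfones; it writes the isopropenyl group directly and returns to 23.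

2. Step 1. What may go wrong: enamine formation on the C6 side next to the ketal, double hydroxymethylation, or loss of enantiopurity through retro-aldol and dehydration of the β-hydroxy ketone. Fallback by auxiliary-controlled alkylation: starting from 1, condensation with RAMP gives the hydrazone F3. Deprotonation with LiN(iPr)2 and alkylation with benzyl chloromethyl ether should give the (8S)-benzyloxymethyl hydrazone F4; RAMP is expected to give the (R) series by analogy with simple cyclohexanone alkylations. Cleavage with aqueous oxalic acid gives the benzyl ether ketone F5, and hydrogenolysis (H2, Pd(OH)2/C, EtOAc) returns to 2.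

3. Step 4. What may go wrong: enolisation of the hindered, α,α'-disubstituted ketone instead of addition of the sluggish acetal Grignard reagent, or loss of the aldehyde acetal during the acid treatment that unmasks the enone. Fallback with a more reactive nucleophile and later oxidative unmasking: starting from 5, allylmagnesium bromide adds to give the allyl carbinol F6 (not isolated). 1 M HCl then gives the allyl enone F7. Lemieux–Johnson cleavage of the terminal alkene (OsO4 cat., NaIO4, 2,6-lutidine, dioxane/H2O) gives the aldehyde F8, and selective acetalisation of the aldehyde (ethylene glycol, PPTS, benzene) returns to 7.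

**Further compounds**
F1 | step 15 | allyl sulfone analogue of 21: C10 side chain (9R)-CH(OTBS)–(8R)-CH(OPMB)–CH=C(CH3)–CH2SO2Ph (E/Z mixture) | [C@H]1([C@@H](O[Si](C)(C)C(C)(C)C)[C@H](OCc3ccc(OC)cc3)C=C(C)CS(=O)(=O)c3ccccc3)CC[C@@H](O2)[C@H](C)[C@@]1(C)CC2=O
F2 | step 15 | lithium carboxylate from lactone opening of F1 | [C@H]1([C@@H](O[Si](C)(C)C(C)(C)C)[C@H](OCc3ccc(OC)cc3)C=C(C)CS(=O)(=O)c3ccccc3)CC[C@@H](O)[C@H](C)[C@@]1(C)CC(=O)[O-].[Li+]
F3 | step 1 | RAMP hydrazone of 1 | COC[C@H]1CCCN1N=C1CCCC2(C1)OCCO2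
F4 | step 1 | RAMP hydrazone of (8R)-8-(benzyloxymethyl)-1,4-dioxaspiro[4.5]decan-7-one | COC[C@H]1CCCN1N=C1CC2(CC[C@@H]1COCc1ccccc1)OCCO2
F5 | step 1 | (8R)-8-(benzyloxymethyl)-1,4-dioxaspiro[4.5]decan-7-one | O=C1CC2(CC[C@@H]1COCc1ccccc1)OCCO2
F6 | step 4 | (8R)-7-allyl-8-{[tert-butyl(diphenyl)silyl]oxymethyl}-6-methyl-1,4-dioxaspiro[4.5]decan-7-ol (epimers at C6 and C7) | CC(C)(C)[Si](OC[C@H]1CCC2(C(C)C1(O)CC=C)OCCO2)(c1ccccc1)c1ccccc1
F7 | step 4 | (4S)-3-allyl-4-{[tert-butyl(diphenyl)silyl]oxymethyl}-2-methylcyclohex-2-en-1-one | CC(C)(C)[Si](OC[C@H]1CCC(=O)C(C)=C1CC=C)(c1ccccc1)c1ccccc1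
F8 | step 4 | 2-[(6S)-6-{[tert-butyl(diphenyl)silyl]oxymethyl}-2-methyl-3-oxocyclohex-1-en-1-yl]acetaldehyde | CC(C)(C)[Si](OC[C@H]1CCC(=O)C(C)=C1CC=O)(c1ccccc1)c1ccccc1
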